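**Plan**

1. Retrosynthetic cuts: the C15 ethyl ester; C8–CH3 (through the 7-ene enol triflate of a C8 ketone); C12–C13 (Negishi); the C19 ester; then ring B across C6–C7 and C5–C10 in one retro-[4+2], which opens ring A as well; C7=C8 (methylenation); C1–C10 (B-alkyl Suzuki–Miyaura); C3–C4 (alkylation).
2. Forward order: the quaternary C4 nitrile 7 is joined to the enol triflate of acetylbutyrolactone. Methylenation gives a 2-methylidene-3-alkylidene-oxolane. One intramolecular Diels–Alder reaction then closes rings A and B together. The oxolane (temporary ring C) is opened afterwards, and the side chain and the C8 methyl group are added.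
3. Enabling feature: ring B is a six-membered ring whose C5–C6 edge (dienophile) and C7–C8–C9–C10 edge (diene) are linked through C1–C4 of ring A, with the C5–C10 bond common to both rings. The oxygen on C8 locks the diene s-cis, later becomes the C8 ketone that delivers the 7-ene with its methyl group, and leaves C12–O as the side-chain handle.
4. Stereochemistry: C4 from a chiral lithium amide alkylation; C5 and C10 from C4 in the cycloaddition (axial nitrile, tether-exo chair, trans fusion); C9 by thermodynamic protonation next to the C8 ketone; 13Z from the vinyl iodide; the angelate from angelic acid.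

Key step: step 7

Remark: locants C1–C20 in names follow the labdane skeleton; C19 is the axial carbon on C4, on the same face as the C10 methyl group.
Assumption: the (R,R)-tetramine base is taken to give the (S)-acid 4; if the induction runs the other way the (S,S)-base is used.
Assumption: ethyl (Z)-3-iodobut-2-enoate, angelic acid and the Tebbe reagent are bought.

**Step 1**
Reactants: 1 tiglic acid; 2 allyl bromide
Product: 4 (2S)-2-ethenyl-2-methylpent-4-enoic acid, via dilithium dienediolate 3 (not isolated)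
Conditions: (R,R)-N,N'-bis(1-phenyl-2-piperidin-1-ylethyl)propane-1,3-diamine, n-BuLi (4 equiv), THF, 0 °C; then 2, −78 °C; aq. HCl
Reagents that add atoms: none
Why: Enantioselective deconjugative α-alkylation of a carboxylic acid dienediolate held in a mixed aggregate with a chiral dilithium amide (traceless-auxiliary enediolate alkylation); α-attack on the reactive allylic bromide creates the C4 quaternary centre, whose configuration is set by the chiral amide.

**Step 2**
Reactants: 4 (2S)-2-ethenyl-2-methylpent-4-enoic acid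
Product: 6 (2S)-2-ethenyl-2-methylpent-4-enamide, via acid chloride 5 (not isolated)
Conditions: (COCl)2, DMF (cat.), CH2Cl2, 0 to 23 °C; then NH3 (dioxane), 0 °C
Reagents that add atoms: ammonia, N
Why: Acyl chloride formation and ammonolysis (standard amide synthesis); the quaternary centre has no α-hydrogen and cannot racemise.

**Step 3**
Reactants: 6 (2S)-2-ethenyl-2-methylpent-4-enamide
Product: 7 (2S)-2-ethenyl-2-methylpent-4-enenitrile
Conditions: (CF3CO)2O, pyridine, CH2Cl2, 0 °C
Reagents that add atoms: none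
Why: Dehydration of a primary amide to the nitrile; the nitrile is the smallest available form of C19 and is inert in the later cycloaddition.

**Step 4**
Reactants: 8 3-acetyloxolan-2-one (α-acetyl-γ-butyrolactone)
Product: 9 (1E)-1-(2-oxooxolan-3-ylidene)ethyl trifluoromethanesulfonate
Conditions: Tf2O, Me4NOH (aq.), toluene, 0 °C
Reagents that add atoms: trifluoromethanesulfonic anhydride, O=S(=O)(OS(=O)(=O)C(F)(F)F)C(F)(F)F
Why: Stereoselective O-triflation of a β-keto lactone enolate under non-chelating Schotten–Baumann conditions; with a tetraalkylammonium counter-ion the enolate oxygen should sit anti to the lactone carbonyl, giving the E enol triflate (triflate cis to the ring CH2, methyl cis to the carbonyl).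

**Step 5**
Reactants: 7 (2S)-2-ethenyl-2-methylpent-4-enenitrile; 9 (1E)-1-(2-oxooxolan-3-ylidene)ethyl trifluoromethanesulfonate
Product: 11 (2S,6E)-2-ethenyl-2-methyl-6-(2-oxooxolan-3-ylidene)heptanenitrile, via alkylborane 10 (not isolated)
Conditions: 9-BBN, THF, 0 to 23 °C; then 9, PdCl2(dppf) (cat.), AsPh3, K3PO4 (aq.), DMF, 23 °C
Reagents that add atoms: none
Why: Chemoselective hydroboration of the allyl terminus (the vinyl group on the quaternary α-cyano carbon is slower for steric and inductive reasons), then B-alkyl Suzuki–Miyaura coupling with retention of the enol triflate geometry, so the tether ends up trans and the methyl cis to the lactone carbonyl.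

**Step 6**
Reactants: 11 (2S,6E)-2-ethenyl-2-methyl-6-(2-oxooxolan-3-ylidene)heptanenitrile
Product: 12 (2S,6E)-2-ethenyl-2-methyl-6-(2-methylideneoxolan-3-ylidene)heptanenitrile
Conditions: Cp2Ti(CH2)(Cl)AlMe2 (Tebbe reagent), pyridine (cat.), THF/toluene, −40 to 0 °C; aq. NaOH; basic alumina
Reagents that add atoms: Tebbe reagent, C[Al-]1(C)C[Ti]([Cl+]1)(C1C=CC=C1)C1C=CC=C1
Why: Tebbe methylenation of the lactone carbonyl, which should be faster at low temperature than attack on the hindered tertiary nitrile; it gives the exocyclic enol ether and thereby the s-cis-locked 2-alkoxy diene C7=C8–C9=C10.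

**Step 7**
Reactants: 12 (2S,6E)-2-ethenyl-2-methyl-6-(2-methylideneoxolan-3-ylidene)heptanenitrile
Product: 13 (5aR,6S,9aS)-6,9a-dimethyl-1,2,4,5,5a,6,7,8,9,9a-decahydronaphtho[2,1-b]furan-6-carbonitrile
Conditions: toluene (0.01 M), 2,6-di-tert-butyl-4-methylphenol (cat.), Et3N (cat.), base-washed sealed tube, 170 °C
Reagents that add atoms: none
Why: Thermal, concerted but asynchronous intramolecular Diels–Alder reaction in which the electron-rich, s-cis-locked 2-alkoxy diene C7=C8–C9=C10 adds across the vinyl group C5=C6, the unhindered C6–C7 bond leading and the congested C5–C10 bond following. The closest known reaction type is the type 1 intramolecular Diels–Alder reaction of 1,7,9-decatrienes that carry an exocyclic (1,2-dialkylidene-cycloalkane) diene. Ring B (C5–C6–C7–C8–C9–C10) closes as the [4+2] cyclohexene and ring A (C10–C1–C2–C3–C4–C5) closes through the four-carbon tether as a six-membered chair, the two rings sharing the new C5–C10 bond. C10 is fixed by the diene geometry (methyl inside, tether outside) and C5 by the tether-exo chair transition state, which gives the trans fusion (H-5 anti to the C10 methyl); the oxolane CH2 on C9 should disfavour the tether-endo, cis-fused alternative by clashing with the C2 hydrogens of the tether. The absolute sense comes from C4: of the two chairs, the one with the small nitrile axial (1,3 to the C10 methyl) and the methyl equatorial should be preferred, and that is the C19-axial arrangement of the target. The step also needs the cycloaddition to outrun the [1,5]-hydrogen shift from the inside methyl and acid-catalysed migration of the enol ether double bond; the locked diene, the gem-disubstituted tether, high dilution and base-washed glass are meant to secure this.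

**Step 8**
Reactants: 13 (5aR,6S,9aS)-6,9a-dimethyl-1,2,4,5,5a,6,7,8,9,9a-decahydronaphtho[2,1-b]furan-6-carbonitrile
Product: 15 [(5aR,6S,9aS)-6,9a-dimethyl-1,2,4,5,5a,6,7,8,9,9a-decahydronaphtho[2,1-b]furan-6-yl]methanol, via aldehyde 14 (not isolated)
Conditions: i-Bu2AlH, toluene, −78 to 0 °C; aq. potassium sodium tartrate (pH 7–8); then NaBH4, MeOH, 0 °C
Reagents that add atoms: water, O
Why: Reduction of the nitrile to the aldimine, neutral hydrolysis to the aldehyde (which should leave the tetrasubstituted enol ether intact) and borohydride reduction to the neopentyl C19 alcohol; no stereocentre is touched.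

**Step 9**
Reactants: 15 [(5aR,6S,9aS)-6,9a-dimethyl-1,2,4,5,5a,6,7,8,9,9a-decahydronaphtho[2,1-b]furan-6-yl]methanol; 16 angelic acid
Product: 18 [(5aR,6S,9aS)-6,9a-dimethyl-1,2,4,5,5a,6,7,8,9,9a-decahydronaphtho[2,1-b]furan-6-yl]methyl (2Z)-2-methylbut-2-enoate, via mixed anhydride 17 (not isolated)
Conditions: 16, 2,4,6-trichlorobenzoyl chloride, Et3N (excess), toluene, 23 °C; then 15, 80 °C (no DMAP)
Reagents that add atoms: none
Why: Yamaguchi-type mixed anhydride esterification without a nucleophilic catalyst, the usual way to acylate a hindered alcohol with angelic acid without isomerisation to the tiglate.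

**Step 10**
Reactants: 18 [(5aR,6S,9aS)-6,9a-dimethyl-1,2,4,5,5a,6,7,8,9,9a-decahydronaphtho[2,1-b]furan-6-yl]methyl (2Z)-2-methylbut-2-enoate
Product: 19 (4S,5R,9R,10S)-12-hydroxy-8-oxo-13,14,15,16,17-pentanorlabdan-19-yl (2Z)-2-methylbut-2-enoate
Conditions: 0.5 M HCl, THF/H2O, 23 °C
Reagents that add atoms: water, O
Why: Acid hydrolysis of the cyclic enol ether releases the C8 ketone and the C12 alcohol; protonation at C9 and equilibration through the enol should place the C9 side chain equatorial (9α-H), the configuration of the target.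

**Step 11**
Reactants: 19 (4S,5R,9R,10S)-12-hydroxy-8-oxo-13,14,15,16,17-pentanorlabdan-19-yl (2Z)-2-methylbut-2-enoate
Product: 20 (4S,5R,9R,10S)-12-iodo-8-oxo-13,14,15,16,17-pentanorlabdan-19-yl (2Z)-2-methylbut-2-enoate
Conditions: I2, PPh3, imidazole, CH2Cl2, 0 °C, dark
Reagents that add atoms: iodine, [I][I]
Why: Appel-type iodination of the primary alcohol under buffered conditions; the ketone and the angelate are not affected.

**Step 12**
Reactants: 20 (4S,5R,9R,10S)-12-iodo-8-oxo-13,14,15,16,17-pentanorlabdan-19-yl (2Z)-2-methylbut-2-enoate; 21 ethyl (Z)-3-iodobut-2-enoate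
Product: 23 ethyl (4S,5R,9R,10S,13Z)-19-{[(2Z)-2-methylbut-2-enoyl]oxy}-8-oxo-17-norlabd-13-en-15-oate, via alkylzinc iodide 22 (not isolated)
Conditions: Zn dust, LiCl, THF, 25–35 °C; then 21, Pd(PPh3)4 (cat.), THF, 25 °C
Reagents that add atoms: none
Why: Zinc insertion into the primary iodide (ketone and esters tolerated) and Negishi coupling with the Z vinyl iodide, which proceeds with retention and fixes the 13Z olefin.

**Step 13**
Reactants: 23 ethyl (4S,5R,9R,10S,13Z)-19-{[(2Z)-2-methylbut-2-enoyl]oxy}-8-oxo-17-norlabd-13-en-15-oate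
Product: 25 ethyl (4S,5R,9R,10S,13Z)-19-{[(2Z)-2-methylbut-2-enoyl]oxy}-8-[(trifluoromethanesulfonyl)oxy]-17-norlabda-7,13-dien-15-oate, via potassium enolate 24 (not isolated)
Conditions: KN(SiMe3)2, THF, −78 °C; then PhNTf2, −78 to 0 °C; aq. NH4Cl
Reagents that add atoms: N-phenylbis(trifluoromethanesulfonimide), O=S(=O)(N(c1ccccc1)S(=O)(=O)C(F)(F)F)C(F)(F)F
Why: Kinetic deprotonation at the less hindered C7 methylene (C9 is tertiary and flanked by the quaternary C10) and O-triflation give the 7-ene enol triflate regioselectively without touching C9.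

**Step 14**
Reactants: 25 ethyl (4S,5R,9R,10S,13Z)-19-{[(2Z)-2-methylbut-2-enoyl]oxy}-8-[(trifluoromethanesulfonyl)oxy]-17-norlabda-7,13-dien-15-oate
Product: 26 ethyl (4S,5R,9S,10R,13Z)-19-{[(2Z)-2-methylbut-2-enoyl]oxy}labda-7,13-dien-15-oate
Conditions: MeZnCl, Pd(PPh3)4 (cat.), THF, 50 °C
Reagents that add atoms: methylzinc chloride, C[Zn]Cl
Why: Palladium-catalysed Negishi methylation of the enol triflate installs the C8 methyl group with the double bond fixed at C7=C8; both esters are inert to the methylzinc reagent.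

**Step 15**
Reactants: 26 ethyl (4S,5R,9S,10R,13Z)-19-{[(2Z)-2-methylbut-2-enoyl]oxy}labda-7,13-dien-15-oate
Product: 27 (4S,5R,9S,10R,13Z)-19-{[(2Z)-2-methylbut-2-enoyl]oxy}labda-7,13-dien-15-oic acid (target)
Conditions: LiOH, THF/H2O, 35 °C; then 1 M HCl to pH 3, 0 °C
Reagents that add atoms: lithium hydroxide, [Li+].[OH-]
Why: Chemoselective saponification: the unhindered ethyl ester should be cleaved while the angelate of the axial neopentyl alcohol is sterically shielded.

**Compound list**

1 | tiglic acid, (E)-2-methylbut-2-enoic acid | C/C=C(\C)C(=O)O | starting material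
2 | allyl bromide | C=CCBr | starting material
3 | dilithium 2-methylbuta-1,3-diene-1,1-diolate (dienediolate of 1) | C=CC(C)=C([O-])[O-].[Li+].[Li+] | intermediate
4 | (2S)-2-ethenyl-2-methylpent-4-enoic acid | OC(=O)[C@@](C=C)(C)CC=C | intermediate
5 | (2S)-2-ethenyl-2-methylpent-4-enoyl chloride | ClC(=O)[C@@](C=C)(C)CC=C | intermediate
6 | (2S)-2-ethenyl-2-methylpent-4-enamide | NC(=O)[C@@](C=C)(C)CC=C | intermediate
7 | (2S)-2-ethenyl-2-methylpent-4-enenitrile | N#C[C@@](C=C)(C)CC=C | intermediate
8 | 3-acetyloxolan-2-one (α-acetyl-γ-butyrolactone) | CC(=O)C1CCOC1=O | starting material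
9 | (1E)-1-(2-oxooxolan-3-ylidene)ethyl trifluoromethanesulfonate | FC(F)(F)S(=O)(=O)O/C(C)=C1\CCOC1=O | intermediate
10 | (2S)-5-(9-borabicyclo[3.3.1]nonan-9-yl)-2-ethenyl-2-methylpentanenitrile | N#C[C@@](C=C)(C)CCCB1C2CCCC1CCC2 | intermediate
11 | (2S,6E)-2-ethenyl-2-methyl-6-(2-oxooxolan-3-ylidene)heptanenitrile | N#C[C@@](C=C)(C)CCC/C(C)=C1\CCOC1=O | intermediate
12 | (2S,6E)-2-ethenyl-2-methyl-6-(2-methylideneoxolan-3-ylidene)heptanenitrile | N#C[C@@](C=C)(C)CCC/C(C)=C1\CCOC1=C | intermediate
13 | (5aR,6S,9aS)-6,9a-dimethyl-1,2,4,5,5a,6,7,8,9,9a-decahydronaphtho[2,1-b]furan-6-carbonitrile (trans-fused rings A/B, axial nitrile cis to the angular methyl, 8,12-epoxy-8-ene) | N#C[C@@]1(C)CCC[C@]2(C)C3=C(CC[C@@H]12)OCC3 | intermediate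
14 | (5aR,6S,9aS)-6,9a-dimethyl-1,2,4,5,5a,6,7,8,9,9a-decahydronaphtho[2,1-b]furan-6-carbaldehyde | O=C[C@@]1(C)CCC[C@]2(C)C3=C(CC[C@@H]12)OCC3 | intermediate
15 | [(5aR,6S,9aS)-6,9a-dimethyl-1,2,4,5,5a,6,7,8,9,9a-decahydronaphtho[2,1-b]furan-6-yl]methanol | OC[C@@]1(C)CCC[C@]2(C)C3=C(CC[C@@H]12)OCC3 | intermediate
16 | angelic acid, (Z)-2-methylbut-2-enoic acid | C/C=C(/C)C(=O)O | starting material
17 | (2Z)-2-methylbut-2-enoic 2,4,6-trichlorobenzoic anhydride | C/C=C(/C)C(=O)OC(=O)c1c(Cl)cc(Cl)cc1Cl | intermediate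
18 | [(5aR,6S,9aS)-6,9a-dimethyl-1,2,4,5,5a,6,7,8,9,9a-decahydronaphtho[2,1-b]furan-6-yl]methyl (2Z)-2-methylbut-2-enoate | C/C=C(/C)C(=O)OC[C@@]1(C)CCC[C@]2(C)C3=C(CC[C@@H]12)OCC3 | intermediate
19 | (4S,5R,9R,10S)-12-hydroxy-8-oxo-13,14,15,16,17-pentanorlabdan-19-yl (2Z)-2-methylbut-2-enoate | C/C=C(/C)C(=O)OC[C@@]1(C)CCC[C@]2(C)[C@@H](CCO)C(=O)CC[C@@H]12 | intermediate
20 | (4S,5R,9R,10S)-12-iodo-8-oxo-13,14,15,16,17-pentanorlabdan-19-yl (2Z)-2-methylbut-2-enoate | C/C=C(/C)C(=O)OC[C@@]1(C)CCC[C@]2(C)[C@@H](CCI)C(=O)CC[C@@H]12 | intermediate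
21 | ethyl (Z)-3-iodobut-2-enoate | CCOC(=O)/C=C(/C)I | starting material
22 | alkylzinc iodide from 20 (C12–ZnI) | C/C=C(/C)C(=O)OC[C@@]1(C)CCC[C@]2(C)[C@@H](CC[Zn]I)C(=O)CC[C@@H]12 | intermediate
23 | ethyl (4S,5R,9R,10S,13Z)-19-{[(2Z)-2-methylbut-2-enoyl]oxy}-8-oxo-17-norlabd-13-en-15-oate | C/C=C(/C)C(=O)OC[C@@]1(C)CCC[C@]2(C)[C@@H](CC/C(C)=C\C(=O)OCC)C(=O)CC[C@@H]12 | intermediate
24 | potassium 7-en-8-olate of 23 | C/C=C(/C)C(=O)OC[C@@]1(C)CCC[C@]2(C)[C@@H](CC/C(C)=C\C(=O)OCC)C([O-])=CC[C@@H]12.[K+] | intermediate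
25 | ethyl (4S,5R,9R,10S,13Z)-19-{[(2Z)-2-methylbut-2-enoyl]oxy}-8-[(trifluoromethanesulfonyl)oxy]-17-norlabda-7,13-dien-15-oate | C/C=C(/C)C(=O)OC[C@@]1(C)CCC[C@]2(C)[C@@H](CC/C(C)=C\C(=O)OCC)C(OS(=O)(=O)C(F)(F)F)=CC[C@@H]12 | intermediate
26 | ethyl (4S,5R,9S,10R,13Z)-19-{[(2Z)-2-methylbut-2-enoyl]oxy}labda-7,13-dien-15-oate | C/C=C(/C)C(=O)OC[C@@]1(C)CCC[C@]2(C)[C@@H](CC/C(C)=C\C(=O)OCC)C(C)=CC[C@@H]12 | intermediate
27 | (4S,5R,9S,10R,13Z)-19-{[(2Z)-2-methylbut-2-enoyl]oxy}labda-7,13-dien-15-oic acid | C/C=C(/C)C(=O)OC[C@@]1(C)CCC[C@]2(C)[C@@H](CC/C(C)=C\C(=O)O)C(C)=CC[C@@H]12 | target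

**Totals**

Total step count: 15. Longest linear sequence: 14 steps (steps 1–3 and 5–15, from tiglic acid); step 4 is a one-step side branch.

**Steps most likely to fail**

Step 7. The cycloaddition may be outrun by a [1,5]-hydrogen shift from the inside methyl group of the locked diene or by migration of the enol ether double bond, and the trans-fusion and facial selectivity may be low. The fallback sets out from lactone 11 and returns at hydroxy ketone 19, replacing the locked cyclic dienyl ether by an open-chain silyloxy diene. MeLi (THF, −78 °C) opens the lactone to the hydroxy enone F1. Silylation of the alcohol (TBSCl, imidazole) and then of the methyl ketone (TBSOTf, Et3N) gives the open-chain 2-silyloxy triene F2, whose C9 substituent is larger and should enforce the trans fusion more strongly. Heating F2 (toluene, sealed tube, 190 °C) gives the silyl enol ether cycloadduct F3. Reduction of the nitrile as in step 8 gives, through the aldehyde F4, the alcohol F5, and angeloylation as in step 9 gives the angelate F6. Aqueous HCl in THF then removes both silyl groups and delivers 19.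

Step 6. The titanium methylidene may add to the nitrile, and the exocyclic enol ether may hydrolyse or isomerise during work-up. The fallback sets out from 11 and returns at 12 by a modified Julia olefination of the lactone, which uses no metal carbene. Lithiated 2-(methylsulfonyl)-1,3-benzothiazole (LiN(SiMe3)2, THF, −78 °C) adds to the lactone carbonyl to give the hemiketal sulfone F7. DBU in THF then triggers the Smiles rearrangement and loss of sulfur dioxide and benzothiazolone, giving 12.

Step 1. The alkylation of the dienediolate may proceed with insufficient enantioselectivity or α/γ regioselectivity. The fallback sets out from 1 and returns at 4 by classical resolution. Alkylation of dienediolate 3, generated with the achiral base LiN(i-Pr)2, with allyl bromide gives the racemic acid F8. Crystallisation of its 1-phenylethylammonium salt F9 (with whichever enantiomer of the amine holds the (S)-acid in the less soluble salt) followed by acidification returns 4.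

**Further compounds**

F1 | step 7 | (2S,6E)-2-ethenyl-7-(2-hydroxyethyl)-2,6-dimethyl-8-oxonon-6-enenitrile | N#C[C@@](C=C)(C)CCC/C(C)=C(\CCO)C(C)=O
F2 | step 7 | (2S,6E)-8-[(tert-butyldimethylsilyl)oxy]-7-{2-[(tert-butyldimethylsilyl)oxy]ethyl}-2-ethenyl-2,6-dimethylnona-6,8-dienenitrile | N#C[C@@](C=C)(C)CCC/C(C)=C(\CCO[Si](C)(C)C(C)(C)C)C(=C)O[Si](C)(C)C(C)(C)C
F3 | step 7 | (4S,5R,10S)-8,12-bis[(tert-butyldimethylsilyl)oxy]-13,14,15,16,17-pentanorlabd-8-ene-19-nitrile | N#C[C@@]1(C)CCC[C@]2(C)C(CCO[Si](C)(C)C(C)(C)C)=C(O[Si](C)(C)C(C)(C)C)CC[C@@H]12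
F4 | step 7 | (4S,5R,10S)-8,12-bis[(tert-butyldimethylsilyl)oxy]-13,14,15,16,17-pentanorlabd-8-en-19-al | O=C[C@@]1(C)CCC[C@]2(C)C(CCO[Si](C)(C)C(C)(C)C)=C(O[Si](C)(C)C(C)(C)C)CC[C@@H]12
F5 | step 7 | (4S,5R,10S)-8,12-bis[(tert-butyldimethylsilyl)oxy]-13,14,15,16,17-pentanorlabd-8-en-19-ol | OC[C@@]1(C)CCC[C@]2(C)C(CCO[Si](C)(C)C(C)(C)C)=C(O[Si](C)(C)C(C)(C)C)CC[C@@H]12
F6 | step 7 | (4S,5R,10S)-8,12-bis[(tert-butyldimethylsilyl)oxy]-13,14,15,16,17-pentanorlabd-8-en-19-yl (2Z)-2-methylbut-2-enoate | C/C=C(/C)C(=O)OC[C@@]1(C)CCC[C@]2(C)C(CCO[Si](C)(C)C(C)(C)C)=C(O[Si](C)(C)C(C)(C)C)CC[C@@H]12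
F7 | step 6 | (2S,6E)-6-{2-[(1,3-benzothiazol-2-ylsulfonyl)methyl]-2-hydroxyoxolan-3-ylidene}-2-ethenyl-2-methylheptanenitrile | N#C[C@@](C=C)(C)CCC/C(C)=C1\CCOC1(O)CS(=O)(=O)c1nc2ccccc2s1
F8 | step 1 | rac-2-ethenyl-2-methylpent-4-enoic acid | OC(=O)C(C=C)(C)CC=C
F9 | step 1 | 1-phenylethylammonium (2S)-2-ethenyl-2-methylpent-4-enoate (hand of the amine not drawn) | [O-]C(=O)[C@@](C=C)(C)CC=C.CC([NH3+])c1ccccc1
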